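**Plan**

- Ring atoms of the lactone are called O1, C2(=O), C3 (carries the 4-methylpent-3-enyl chain), C4 (=CH), C5 (CH2), C6 (C(OH)CH3) and C7 (CH–O, carries the side chain).
- Retrosynthetic cuts, in order: the acetate C–O bond; the C3=C4 double bond of the oxepin-2-one ring; the ester bond O1–C2; the C4–C5 bond (vinyl onto an epoxide CH2). What remains is an epoxy alcohol whose ten skeletal carbons are those of geraniol.
- Forward: geraniol → silyl ether → 6,7-epoxide → isopropenyl carbinol → epoxy alcohol → vinyl opening → ester with a 2-substituted acrylic acid (fragment 2, three steps) → closure of the seven-membered ring at C3=C4 → desilylation → acetylation.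
- Enabling feature: the acyl oxygen O1 on C7 and the allyl group on the neighbouring quaternary carbinol C6 hold the acrylate =CH2 on C3 and the only monosubstituted alkene (C4) within reach. The seven-membered ring is the only ring and it forces the Z enoate geometry.
- Stereochemistry: C6 (R) and C7 (S) both come from one Sharpless kinetic-resolution epoxidation with L-(+)-diisopropyl tartrate; later steps break no bond at either center. The E side-chain alkene is that of geraniol.

Key step: step 10

Remark: the kinetic resolution in step 7 can convert at most half of racemic 9; the slow (R)-enantiomer is separated by chromatography.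

**Fragment 2 (acid)**

Step 1
Reactants: 1 triethyl phosphonoacetate; 2 5-bromo-2-methylpent-2-ene
Product: 3 ethyl 2-(diethoxyphosphoryl)-6-methylhept-5-enoate (racemic)
Conditions: NaH, DMF, 0 °C; then 2, 60 °C
Reagents that add atoms: none
Why: C-alkylation (SN2) of the sodium phosphonoacetate anion by an unhindered primary bromide is standard, and the α-center may stay racemic because it becomes sp2 in step 2.

Step 2
Reactants: 3 ethyl 2-(diethoxyphosphoryl)-6-methylhept-5-enoate
Product: 4 ethyl 6-methyl-2-methylidenehept-5-enoate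
Conditions: 37% aq. HCHO, K2CO3, THF/H2O, rt → 60 °C
Reagents that add atoms: formaldehyde, C=O
Why: Horner–Wadsworth–Emmons olefination of formaldehyde by an α-alkylphosphonoacetate under aqueous carbonate conditions is the classical entry to 2-alkylacrylates.

Step 3
Reactants: 4 ethyl 6-methyl-2-methylidenehept-5-enoate
Product: 5 6-methyl-2-methylidenehept-5-enoic acid
Conditions: LiOH, THF/H2O, 0 °C → rt; then aq. HCl to pH 3
Reagents that add atoms: lithium hydroxide, [Li+].[OH-]
Why: Ester saponification (acyl substitution) at or below room temperature should be faster than conjugate addition of hydroxide to the hindered 2-substituted acrylate.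

**Fragment 1 and endgame**

Step 4
Reactants: 6 geraniol
Product: 7 tert-butyl{[(2E)-3,7-dimethylocta-2,6-dien-1-yl]oxy}diphenylsilane (geranyl TBDPS ether)
Conditions: TBDPSCl, imidazole, CH2Cl2, 0 °C → rt
Reagents that add atoms: tert-butyl(chloro)diphenylsilane, CC(C)(C)[Si](Cl)(c1ccccc1)c1ccccc1
Why: Silylation of the primary allylic alcohol gives an ether that keeps this hydroxyl out of the titanium epoxidation of step 7 and survives the Grignard reagent of step 8.

Step 5
Reactants: 7 geranyl TBDPS ether
Product: 8 tert-butyl{[(2E)-5-(3,3-dimethyloxiran-2-yl)-3-methylpent-2-en-1-yl]oxy}diphenylsilane (racemic 6,7-epoxide)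
Conditions: mCPBA (1.0 equiv), NaHCO3, CH2Cl2, −20 °C
Reagents that add atoms: 3-chloroperoxybenzoic acid, OOC(=O)c1cccc(Cl)c1
Why: Prilezhaev epoxidation should prefer the terminal trisubstituted alkene, because the 2,3-alkene is deactivated by the allylic silyloxy group; the new center is racemic and is resolved in step 7.

Step 6
Reactants: 8 racemic 6,7-epoxide
Product: 9 (6E)-8-[(tert-butyldiphenylsilyl)oxy]-2,6-dimethylocta-1,6-dien-3-ol (racemic)
Conditions: Al(OiPr)3, toluene, 110 °C
Reagents that add atoms: none
Why: Aluminium-alkoxide-promoted isomerization of a trisubstituted epoxide to an allylic alcohol (syn-elimination through a cyclic transition state) opens the tertiary C–O bond and takes a proton from a methyl group, giving the isopropenyl carbinol without touching the C–O bond at the secondary carbon.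

Step 7
Reactants: 9 racemic isopropenyl carbinol
Product: 10 (1S,4E)-6-[(tert-butyldiphenylsilyl)oxy]-4-methyl-1-[(2R)-2-methyloxiran-2-yl]hex-4-en-1-ol
Conditions: Ti(OiPr)4 (10 mol%), L-(+)-diisopropyl tartrate (15 mol%), t-BuOOH (0.6 equiv), 4 Å MS, CH2Cl2, −20 °C
Reagents that add atoms: tert-butyl hydroperoxide, CC(C)(C)OO
Why: Sharpless kinetic-resolution epoxidation: with the L-(+)-tartrate the (S)-carbinol should react fast and give the erythro epoxy alcohol, which sets C7 (S, by selection of the enantiomer) and C6 (R, by reagent-controlled face selection on the 1,1-disubstituted alkene); the side-chain alkene is not an allylic alcohol and should stay inert, and the (R)-enantiomer of 9 should remain.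

Step 8
Reactants: 10 epoxy alcohol
Product: 11 (4R,5S,8E)-10-[(tert-butyldiphenylsilyl)oxy]-4,8-dimethyldeca-1,8-diene-4,5-diol
Conditions: vinylmagnesium bromide (4 equiv), CuI (20 mol%), THF, −40 → −10 °C; aq. NH4Cl
Reagents that add atoms: vinylmagnesium bromide, C=C[Mg]Br
Why: Copper-catalysed Grignard opening of a 2,2-disubstituted epoxide takes place by SN2 at the unhindered CH2, so the tertiary C–O bond at C6 and the carbinol C7 keep their configuration and the allyl group (C5–C4) is in place.

Step 9
Reactants: 11 diol; 5 6-methyl-2-methylidenehept-5-enoic acid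
Product: 12 (4R,5S,8E)-10-[(tert-butyldiphenylsilyl)oxy]-4-hydroxy-4,8-dimethyldeca-1,8-dien-5-yl 6-methyl-2-methylidenehept-5-enoate
Conditions: DIC, DMAP (0.3 equiv), CH2Cl2, 0 °C → rt
Reagents that add atoms: none
Why: Steglich esterification should acylate the secondary hydroxyl at C7 and leave the tertiary hydroxyl at C6 free, and no bond at a stereocenter is broken.

Step 10
Reactants: 12 acrylate ester
Product: 13 (6R,7S)-7-{(3E)-5-[(tert-butyldiphenylsilyl)oxy]-3-methylpent-3-en-1-yl}-6-hydroxy-6-methyl-3-(4-methylpent-3-en-1-yl)-6,7-dihydrooxepin-2(5H)-one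
Conditions: second-generation Grubbs catalyst, (H2IMes)(PCy3)Cl2Ru=CHPh (10 mol%), toluene (0.002 M), 80 °C, argon stream
Reagents that add atoms: none
Why: Ring-closing olefin metathesis (Chauvin mechanism): the ruthenium benzylidene should load on the allyl group at C4, the only monosubstituted alkene of 12, and the resulting alkylidene adds across the 1,1-disubstituted acrylate C3=CH2 to a ruthenacyclobutane that collapses to the C3=C4 bond with loss of ethene. The closest known reaction type is the ring-closing metathesis of acrylate and methacrylate esters of homoallylic and bis-homoallylic alcohols to α,β-unsaturated six- and seven-membered lactones. The one ring closed is the seven-membered oxepin-2-one, closed at C3=C4 with the ester linkage O1–C2 as the tether; the quaternary C6 and a hydrogen bond from its free hydroxyl to the ester carbonyl should favour the folded s-cis ester conformer. No stereocenter is formed, C6 and C7 are not touched, and the trisubstituted enoate can only be Z (C2 and C5 cis) inside the seven-membered ring. The step needs chemoselectivity among four alkenes: the two trisubstituted alkenes are the slowest partners for a ruthenium alkylidene, and closure onto the side-chain alkene (carbocyclic seven-membered ring through a crowded metallacycle next to the bulky silyl ether) or onto the prenyl terminus (ten-membered ring) should lose against closure onto the acrylate. High dilution suppresses dimerization and the argon stream removes ethene.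

Step 11
Reactants: 13 lactone silyl ether
Product: 14 (6R,7S)-6-hydroxy-7-[(3E)-5-hydroxy-3-methylpent-3-en-1-yl]-6-methyl-3-(4-methylpent-3-en-1-yl)-6,7-dihydrooxepin-2(5H)-one
Conditions: HF·pyridine, pyridine, THF, 0 °C → rt
Reagents that add atoms: none
Why: Fluoride-mediated desilylation under buffered, non-basic conditions should free the primary allylic alcohol without acyl migration in the hydroxy lactone or ionization of the tertiary alcohol.

Step 12
Reactants: 14 hydroxy lactone
Product: 15 the target, (6R,7S)-7-[(3E)-5-acetoxy-3-methylpent-3-en-1-yl]-6-hydroxy-6-methyl-3-(4-methylpent-3-en-1-yl)-6,7-dihydrooxepin-2(5H)-one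
Conditions: Ac2O, pyridine, CH2Cl2, 0 °C
Reagents that add atoms: acetic anhydride, CC(=O)OC(C)=O
Why: Acylation with acetic anhydride and pyridine, without a stronger acyl-transfer catalyst, should acetylate the primary allylic alcohol and leave the hindered tertiary alcohol untouched.

**Compound list**

1 | triethyl phosphonoacetate | CCOC(=O)CP(=O)(OCC)OCC | starting material
2 | 5-bromo-2-methylpent-2-ene | CC(C)=CCCBr | starting material
3 | ethyl 2-(diethoxyphosphoryl)-6-methylhept-5-enoate (racemic) | CCOC(=O)C(CCC=C(C)C)P(=O)(OCC)OCC | intermediate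
4 | ethyl 6-methyl-2-methylidenehept-5-enoate | CCOC(=O)C(=C)CCC=C(C)C | intermediate
5 | 6-methyl-2-methylidenehept-5-enoic acid | OC(=O)C(=C)CCC=C(C)C | intermediate
6 | geraniol | CC(C)=CCC/C(C)=C/CO | starting material
7 | geranyl tert-butyldiphenylsilyl ether | CC(C)=CCC/C(C)=C/CO[Si](c1ccccc1)(c1ccccc1)C(C)(C)C | intermediate
8 | tert-butyl{[(2E)-5-(3,3-dimethyloxiran-2-yl)-3-methylpent-2-en-1-yl]oxy}diphenylsilane (racemic) | CC1(C)OC1CC/C(C)=C/CO[Si](c1ccccc1)(c1ccccc1)C(C)(C)C | intermediate
9 | (6E)-8-[(tert-butyldiphenylsilyl)oxy]-2,6-dimethylocta-1,6-dien-3-ol (racemic) | C=C(C)C(O)CC/C(C)=C/CO[Si](c1ccccc1)(c1ccccc1)C(C)(C)C | intermediate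
10 | (1S,4E)-6-[(tert-butyldiphenylsilyl)oxy]-4-methyl-1-[(2R)-2-methyloxiran-2-yl]hex-4-en-1-ol | CC(C)(C)[Si](c1ccccc1)(c1ccccc1)OC/C=C(\C)CC[C@H](O)[C@@]1(C)CO1 | intermediate
11 | (4R,5S,8E)-10-[(tert-butyldiphenylsilyl)oxy]-4,8-dimethyldeca-1,8-diene-4,5-diol | CC(C)(C)[Si](c1ccccc1)(c1ccccc1)OC/C=C(\C)CC[C@H](O)[C@](C)(O)CC=C | intermediate
12 | (4R,5S,8E)-10-[(tert-butyldiphenylsilyl)oxy]-4-hydroxy-4,8-dimethyldeca-1,8-dien-5-yl 6-methyl-2-methylidenehept-5-enoate | CC(C)(C)[Si](c1ccccc1)(c1ccccc1)OC/C=C(\C)CC[C@H](OC(=O)C(=C)CCC=C(C)C)[C@](C)(O)CC=C | intermediate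
13 | (6R,7S)-7-{(3E)-5-[(tert-butyldiphenylsilyl)oxy]-3-methylpent-3-en-1-yl}-6-hydroxy-6-methyl-3-(4-methylpent-3-en-1-yl)-6,7-dihydrooxepin-2(5H)-one | CC(C)(C)[Si](c1ccccc1)(c1ccccc1)OC/C=C(\C)CC[C@@H]1OC(=O)C(CCC=C(C)C)=CC[C@@]1(C)O | intermediate
14 | (6R,7S)-6-hydroxy-7-[(3E)-5-hydroxy-3-methylpent-3-en-1-yl]-6-methyl-3-(4-methylpent-3-en-1-yl)-6,7-dihydrooxepin-2(5H)-one | OC/C=C(\C)CC[C@@H]1OC(=O)C(CCC=C(C)C)=CC[C@@]1(C)O | intermediate
15 | (6R,7S)-7-[(3E)-5-acetoxy-3-methylpent-3-en-1-yl]-6-hydroxy-6-methyl-3-(4-methylpent-3-en-1-yl)-6,7-dihydrooxepin-2(5H)-one | CC(=O)OC/C=C(\C)CC[C@@H]1OC(=O)C(CCC=C(C)C)=CC[C@@]1(C)O | target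

**Step count**

Total: 12 steps. Longest linear sequence: 9 steps (steps 4 to 12, geraniol to 15); fragment 2 takes 3 steps (steps 1 to 3) and enters at step 9.

**Steps most likely to fail**

Step 10 (ring closure). The ruthenium alkylidene at C4 may close onto the trisubstituted side-chain alkene or oligomerize faster than it engages the hindered, electron-poor acrylate, which must first adopt the s-cis ester conformer. The fallback closes the same bond by carbonyl olefination and sets out from epoxy alcohol 10. 2-Lithio-1,3-dithiane (from 1,3-dithiane and n-BuLi, THF, −30 → 0 °C) should open the epoxide at CH2 to give (2R,3S,6E)-8-[(tert-butyldiphenylsilyl)oxy]-1-(1,3-dithian-2-yl)-2,6-dimethyloct-6-ene-2,3-diol F1. Phosphonate ester 3 is saponified (LiOH, THF/H2O) to 2-(diethoxyphosphoryl)-6-methylhept-5-enoic acid F2, which is coupled to the secondary hydroxyl of F1 (DIC, DMAP, CH2Cl2) to give the phosphonoester F3. Hydrolysis of the dithiane (MeI, CaCO3, MeCN/H2O) should give the β-hydroxy aldehyde F4, in which the only free hydroxyl is the tertiary one and cannot form a lactol. An intramolecular Horner–Wadsworth–Emmons olefination under Masamune–Roush conditions (LiCl, DBU, MeCN, high dilution) then closes C3=C4, Z by ring constraint, and the route is rejoined at 13.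

Step 7 (kinetic resolution). The rate difference between the enantiomers of 9 may be too small, or the Lewis-acidic titanium alkoxide may open the acid-sensitive 2,2-disubstituted epoxide; in any case half of the material is lost. The fallback sets out from racemic 9. Dess–Martin periodinane should give the enone (6E)-8-[(tert-butyldiphenylsilyl)oxy]-2,6-dimethylocta-1,6-dien-3-one F5. Corey–Bakshi–Shibata reduction with (R)-2-methyl-CBS-oxazaborolidine and catecholborane (toluene, −78 °C), with the isopropenyl group as the large substituent, should give (3S,6E)-8-[(tert-butyldiphenylsilyl)oxy]-2,6-dimethylocta-1,6-dien-3-ol F6. Hydroxyl-directed epoxidation with VO(acac)2 and t-BuOOH, which is erythro-selective for 2-substituted allylic alcohols, should then lead to 10, where the route is rejoined.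

Step 9 (esterification). Acylation of the secondary hydroxyl next to the quaternary carbinol by an α-branched acid may be slow, so that rearrangement of the activated acid to an N-acylurea takes over. The fallback builds the acrylate on the alcohol and sets out from diol 11. The small diethylphosphonoacetic acid is coupled first (DIC, DMAP) to give the phosphonoacetate F7. Its carbanion (NaH, 1.0 equiv, DMF) is alkylated with bromide 2 to give the α-(4-methylpent-3-enyl) phosphonoester F8. A Horner–Wadsworth–Emmons reaction with aqueous formaldehyde and K2CO3 then gives 12, where the route is rejoined.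

**Further compounds**

F1 | step 10 | (2R,3S,6E)-8-[(tert-butyldiphenylsilyl)oxy]-1-(1,3-dithian-2-yl)-2,6-dimethyloct-6-ene-2,3-diol | CC(C)(C)[Si](c1ccccc1)(c1ccccc1)OC/C=C(\C)CC[C@H](O)[C@](C)(O)CC1SCCCS1
F2 | step 10 | 2-(diethoxyphosphoryl)-6-methylhept-5-enoic acid (racemic) | OC(=O)C(CCC=C(C)C)P(=O)(OCC)OCC
F3 | step 10 | (2R,3S,6E)-8-[(tert-butyldiphenylsilyl)oxy]-1-(1,3-dithian-2-yl)-2-hydroxy-2,6-dimethyloct-6-en-3-yl 2-(diethoxyphosphoryl)-6-methylhept-5-enoate (epimers at the phosphonate carbon) | CC(C)(C)[Si](c1ccccc1)(c1ccccc1)OC/C=C(\C)CC[C@H](OC(=O)C(CCC=C(C)C)P(=O)(OCC)OCC)[C@](C)(O)CC1SCCCS1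
F4 | step 10 | (3R,4S,7E)-9-[(tert-butyldiphenylsilyl)oxy]-3-hydroxy-3,7-dimethyl-1-oxonon-7-en-4-yl 2-(diethoxyphosphoryl)-6-methylhept-5-enoate (epimers at the phosphonate carbon) | CC(C)(C)[Si](c1ccccc1)(c1ccccc1)OC/C=C(\C)CC[C@H](OC(=O)C(CCC=C(C)C)P(=O)(OCC)OCC)[C@](C)(O)CC=O
F5 | step 7 | (6E)-8-[(tert-butyldiphenylsilyl)oxy]-2,6-dimethylocta-1,6-dien-3-one | C=C(C)C(=O)CC/C(C)=C/CO[Si](c1ccccc1)(c1ccccc1)C(C)(C)C
F6 | step 7 | (3S,6E)-8-[(tert-butyldiphenylsilyl)oxy]-2,6-dimethylocta-1,6-dien-3-ol | CC(C)(C)[Si](c1ccccc1)(c1ccccc1)OC/C=C(\C)CC[C@H](O)C(C)=C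
F7 | step 9 | (4R,5S,8E)-10-[(tert-butyldiphenylsilyl)oxy]-4-hydroxy-4,8-dimethyldeca-1,8-dien-5-yl 2-(diethoxyphosphoryl)acetate | CC(C)(C)[Si](c1ccccc1)(c1ccccc1)OC/C=C(\C)CC[C@H](OC(=O)CP(=O)(OCC)OCC)[C@](C)(O)CC=C
F8 | step 9 | (4R,5S,8E)-10-[(tert-butyldiphenylsilyl)oxy]-4-hydroxy-4,8-dimethyldeca-1,8-dien-5-yl 2-(diethoxyphosphoryl)-6-methylhept-5-enoate (epimers at the phosphonate carbon) | CC(C)(C)[Si](c1ccccc1)(c1ccccc1)OC/C=C(\C)CC[C@H](OC(=O)C(CCC=C(C)C)P(=O)(OCC)OCC)[C@](C)(O)CC=C
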